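1. In Tuesday's run L = ln(substrate charged/substrate left) grows by a factor of 3.92 from 20.0 min to 40.0 min, while the time grows by a factor of 2.00.

| flask | substrate | coupling partner | precatalyst | remark |
|---|---|---|---|---|
| Tuesday's | 20 mM | 100 mM | 4 mM | run made earlier |
| flask | 20 mM | 100 mM | 2.0 mM |  |

Tuesday's run (percent of the substrate charged)

| time / min | target / % | substrate / % |
|---|---|---|
| 3.00 | 0.1 | 100.0 |
| 5.00 | 1.0 | 100.5 |
| 10.0 | 1.3 | 96.2 |
| 20.0 | 12.9 | 86.9 |
| 40.0 | 42.7 | 57.7 |

(standard deviation of a reading: 1 percentage point)

- factor on the rate of making target when 50% of the substrate are converted if coupling partner is charged twice over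
- factor on the rate when 50% of the substrate are converted if precatalyst is charged at 10 mM instead

- no earlier run changes the charge of coupling partner; that part of a forecast is a guess
- no earlier run changes the charge of precatalyst; that part of a forecast is a guess

2. L growing with the square of time is read here as catalyst forming steadily from precatalyst, so that catalyst present goes as charge c times time t. Half conversion then comes at a time proportional to 1/√c.

3. The last reading of Tuesday's run puts half conversion in that run, at 4 mM precatalyst, at 44.9 min. This gives two times: the flask's half-conversion time t_F = 63.5 min, and t_X = 28.4 min at 10 mM.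

4. The rate at half conversion goes as c·t. The charge rises by a factor of 5.00 from the flask's 2.0 mM, so this reckoning gives 2.24. If coupling partner is first order, a guess, a partner factor of 2 gives 1.41.

5. The forecast gives 1.7 (1.2 to 2.6) and 1.4 (1 to 2.1): “A 2.5-fold precatalyst increase then gives about 1.6”. The reckoning above, which steps up from the flask's 2.0 mM, stands higher on precatalyst.

6. The simulation gives 2.51 for precatalyst and 1.56 for coupling partner.

    precatalyst → catalyst (k = 1.60 × 10⁻⁴ s⁻¹)
    substrate + coupling partner + catalyst → target + catalyst, rate k2*[substrate]*[coupling partner]*[catalyst]/(1 + ([substrate]/sat2)) (14.0 mM, k = 7.20 M⁻² s⁻¹)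
    substrate + coupling partner → uncatalysed product (k = 2.50 × 10⁻⁵ M⁻¹ s⁻¹)

The flask reaches half conversion at 65.7 min, against t_F = 63.5 min, and the 10 mM charge gives 2.51, above the reckoned 2.24. In the flask, precatalyst kept turning into catalyst with a half-life of 1.2 h: catalyst stood at 15.9% of the catalyst charged after 0.300 h and 57.9% after 1.50 h, while substrate fell to 26.5%. After 3.00 h substrate, the limiting reagent, was down to 0.406%, with 17.8% of the catalyst charged still precatalyst.

All runs are simulated for an exercise; noise was put on by code.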